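**Plan**

1. Retrosynthesis (tetralin locants: C1 carries the pendant aryl, C2 the CH2O-acyl arm C9', C3 the CH2OH arm C9): cut the C9'–O coumarate ester, then the C1–C2 bond of ring B, then the C8a–C1 bond (aryllithium + aldehyde), then the C3–C4 bond (auxiliary alkylation).
2. Forward: the ring A benzyl bromide (from 6-bromovanillin) alkylates a pent-4-enoyl imide, the imide carbon becomes the protected C9 arm, the aryl bromide is lithiated and added to protected vanillin (pendant ring), the allyl end is cut to the C9' aldehyde, and ring B is closed last.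
3. Enabling feature: C1 is bonded to C8a of ring A (para to the C6 methoxy) and to C1' of the pendant ring (para to the C4' oxygen) and has no β-hydrogen, so it ionizes cleanly to a diarylmethyl cation; C2 is alpha to C9', which at the aldehyde level makes C2 an enamine carbon.
4. Stereochemistry: C3 comes from the Evans alkylation with (R)-4-benzyloxazolidin-2-one; C1 and C2 are both set in the ring closure under control of C3 (chair-like, all-equatorial), which should give the all-trans (1S,2R,3R) array.
5. End game: reduction of the C9' aldehyde, Steglich esterification with silylated p-coumaric acid, one global desilylation.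

Key step: step 11

Remark: the five starting materials (1, 5, 6, 12, 21) are taken to be commercial; the carbinol configuration at C1 in 15–17 is left unspecified because C1 becomes planar in step 11.

**Step 1**
Reactants: 1 6-bromovanillin (2-bromo-4-hydroxy-5-methoxybenzaldehyde)
Product: 2 2-bromo-5-methoxy-4-(triisopropylsilyloxy)benzaldehyde
Conditions: TIPSCl, imidazole, DMF, rt
Reagents that add atoms: triisopropylsilyl chloride, CC(C)[Si](Cl)(C(C)C)C(C)C
Why: Phenol silylation; the hindered aryl TIPS ether should survive the enolate, hydride and aryllithium steps and falls to fluoride at the end.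

**Step 2**
Reactants: 2 2-bromo-5-methoxy-4-(triisopropylsilyloxy)benzaldehyde
Product: 3 [2-bromo-5-methoxy-4-(triisopropylsilyloxy)phenyl]methanol
Conditions: NaBH4, MeOH/THF, 0 °C
Reagents that add atoms: none
Why: Chemoselective borohydride reduction of the aldehyde; aryl bromide and silyl ether are inert.

**Step 3**
Reactants: 3 [2-bromo-5-methoxy-4-(triisopropylsilyloxy)phenyl]methanol
Product: 4 2-bromo-5-methoxy-4-(triisopropylsilyloxy)benzyl bromide
Conditions: CBr4, PPh3, CH2Cl2, 0 °C (used without storage)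
Reagents that add atoms: carbon tetrabromide, BrC(Br)(Br)Br
Why: Appel bromination of the benzylic alcohol under neutral conditions that spare the aryl silyl ether.

**Step 4**
Reactants: 5 (R)-4-benzyloxazolidin-2-one; 6 pent-4-enoyl chloride
Product: 7 (R)-4-benzyl-3-(pent-4-enoyl)oxazolidin-2-one
Conditions: Et3N, DMAP (10 mol%), CH2Cl2, 0 °C → rt
Reagents that add atoms: none
Why: DMAP-catalysed N-acylation of the oxazolidinone attaches the auxiliary to the future C9–C3–C2–C9' chain.

**Step 5**
Reactants: 7 (R)-4-benzyl-3-(pent-4-enoyl)oxazolidin-2-one; 4 2-bromo-5-methoxy-4-(triisopropylsilyloxy)benzyl bromide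
Product: 9 (R)-4-benzyl-3-{(S)-2-[2-bromo-5-methoxy-4-(triisopropylsilyloxy)benzyl]pent-4-enoyl}oxazolidin-2-one, via sodium Z-enolate of the imide 8 (not isolated)
Conditions: NaN(SiMe3)2, THF, −78 °C; then 4, −78 → −30 °C
Reagents that add atoms: none
Why: Evans asymmetric alkylation; the chelated Z-enolate is benzylated on the face opposite the C4 benzyl group of the auxiliary, which sets C3 (the C3–C4 bond) in the sense the target needs.

**Step 6**
Reactants: 9 (R)-4-benzyl-3-{(S)-2-[2-bromo-5-methoxy-4-(triisopropylsilyloxy)benzyl]pent-4-enoyl}oxazolidin-2-one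
Product: 10 (S)-2-[2-bromo-5-methoxy-4-(triisopropylsilyloxy)benzyl]pent-4-en-1-ol
Conditions: LiBH4, MeOH (1 eq), Et2O, 0 °C
Reagents that add atoms: none
Why: Reductive cleavage of the N-acyl oxazolidinone gives the C9 primary alcohol without touching the stereocenter; the auxiliary is recovered.

**Step 7**
Reactants: 10 (S)-2-[2-bromo-5-methoxy-4-(triisopropylsilyloxy)benzyl]pent-4-en-1-ol
Product: 11 (S)-{2-[2-bromo-5-methoxy-4-(triisopropylsilyloxy)benzyl]pent-4-enyloxy}(tert-butyl)diphenylsilane
Conditions: TBDPSCl, imidazole, CH2Cl2, rt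
Reagents that add atoms: tert-butyldiphenylsilyl chloride, CC(C)(C)[Si](Cl)(c1ccccc1)c1ccccc1
Why: Silylation of the primary alcohol; the acid-stable TBDPS ether keeps the C9 oxygen distinct from the C9' oxygen through the acidic key step.

**Step 8**
Reactants: 12 vanillin
Product: 13 3-methoxy-4-(triisopropylsilyloxy)benzaldehyde
Conditions: TIPSCl, imidazole, DMF, rt
Reagents that add atoms: triisopropylsilyl chloride, CC(C)[Si](Cl)(C(C)C)C(C)C
Why: Phenol silylation so that the aldehyde can accept an aryllithium.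

**Step 9**
Reactants: 11 (S)-{2-[2-bromo-5-methoxy-4-(triisopropylsilyloxy)benzyl]pent-4-enyloxy}(tert-butyl)diphenylsilane; 13 3-methoxy-4-(triisopropylsilyloxy)benzaldehyde
Product: 15 {2-[(S)-2-(tert-butyldiphenylsilyloxymethyl)pent-4-enyl]-4-methoxy-5-(triisopropylsilyloxy)phenyl}[3-methoxy-4-(triisopropylsilyloxy)phenyl]methanol (both carbinol epimers), via aryllithium 14 (not isolated)
Conditions: t-BuLi (2.05 eq), THF, −78 °C; then 13, −78 → −30 °C; H2O
Reagents that add atoms: none
Why: Bromine–lithium exchange followed by 1,2-addition to the aldehyde forms the C8a–C1 bond; at −78 °C carbolithiation of the remote alkene should not compete.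

**Step 10**
Reactants: 15 the diarylmethanol of step 9
Product: 17 (R)-3-(tert-butyldiphenylsilyloxymethyl)-4-{2-[hydroxy(3-methoxy-4-(triisopropylsilyloxy)phenyl)methyl]-5-methoxy-4-(triisopropylsilyloxy)phenyl}butanal, via vicinal diol 16 (not isolated)
Conditions: OsO4 (2 mol%), NaIO4 (4 eq), 2,6-lutidine, dioxane/H2O (3:1), rt
Reagents that add atoms: osmium tetroxide, O=[Os](=O)(=O)=O (catalytic oxygen carrier); sodium periodate, [Na+].[O-]I(=O)(=O)=O (terminal oxygen source)
Why: Lemieux–Johnson oxidative cleavage of the monosubstituted alkene unveils the C9' aldehyde; C3 is β to the carbonyl and cannot epimerize, and no free phenol is present for periodate to attack.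

**Step 11**
Reactants: 17 the hydroxy aldehyde of step 10
Product: 19 (1S,2R,3R)-3-(tert-butyldiphenylsilyloxymethyl)-6-methoxy-1-[3-methoxy-4-(triisopropylsilyloxy)phenyl]-7-(triisopropylsilyloxy)-1,2,3,4-tetrahydronaphthalene-2-carbaldehyde, via enamine carbenium trifluoroacetate 18 (not isolated)
Conditions: pyrrolidine (20 mol%), TFA (40 mol%), CH2Cl2/HFIP (4:1), 0.01 M, 0 °C → rt
Reagents that add atoms: none
Why: TFA in the ionizing medium should convert either carbinol epimer into a diarylmethyl cation at C1, stabilized through C8a by the para C6 methoxy group of ring A and through C1' by the para silyloxy group of the pendant ring and unable to eliminate for lack of a β-hydrogen, while pyrrolidine condenses with the C9' aldehyde to the E-enamine whose C2 attacks C1; the water released in the ionization hydrolyses the resulting iminium ion and returns the catalyst. The closest known reaction type is the SN1-type enamine α-alkylation of aldehydes with diarylmethanols, run here intramolecularly. Ring B closes in a 6-(enolexo)-exo-trig mode through a chair-like transition state. C2 is controlled by C3: allylic 1,3-strain holds the C3–H bond in the enamine plane, the tether delivers C1 to the face that carries C4, and C9' should therefore end trans to C9, an outcome that enamine/iminium equilibration of this epimerizable centre also favours thermodynamically. C1 is controlled by the geometry of the cation, in which the pendant aryl lies on the side of C8–H, away from the C4 methylene, and so becomes pseudo-equatorial and trans to C9'. The step needs intramolecular C-alkylation to outrun intermolecular Friedel–Crafts capture by the electron-rich rings, which high dilution, the silylated phenols and the six-membered transition state should secure.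

**Step 12**
Reactants: 19 the tetralin aldehyde of step 11
Product: 20 [(1S,2R,3R)-3-(tert-butyldiphenylsilyloxymethyl)-6-methoxy-1-[3-methoxy-4-(triisopropylsilyloxy)phenyl]-7-(triisopropylsilyloxy)-1,2,3,4-tetrahydronaphthalen-2-yl]methanol
Conditions: NaBH4, MeOH/THF, 0 °C
Reagents that add atoms: none
Why: Borohydride reduction of the aldehyde gives the free C9' alcohol beside the silylated C9 oxygen and removes the epimerizable centre.

**Step 13**
Reactants: 21 (E)-p-coumaric acid
Product: 23 (E)-3-[4-(tert-butyldimethylsilyloxy)phenyl]acrylic acid, via bis-silylated coumaric acid 22 (not isolated)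
Conditions: TBSCl (2.5 eq), imidazole, DMF, rt; then AcOH/THF/H2O, rt
Reagents that add atoms: tert-butyldimethylsilyl chloride, CC(C)(C)[Si](C)(C)Cl
Why: Exhaustive silylation followed by selective hydrolysis of the much more labile silyl ester leaves the phenol protected and the acid free.

**Step 14**
Reactants: 20 the primary alcohol of step 12; 23 (E)-3-[4-(tert-butyldimethylsilyloxy)phenyl]acrylic acid
Product: 25 [(1S,2R,3R)-3-(tert-butyldiphenylsilyloxymethyl)-6-methoxy-1-[3-methoxy-4-(triisopropylsilyloxy)phenyl]-7-(triisopropylsilyloxy)-1,2,3,4-tetrahydronaphthalen-2-yl]methyl (E)-3-[4-(tert-butyldimethylsilyloxy)phenyl]acrylate, via O-acylisourea 24 (not isolated)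
Conditions: DCC, DMAP (20 mol%), CH2Cl2, 0 °C → rt
Reagents that add atoms: none
Why: Steglich esterification of the only free hydroxyl; all phenols and the C9 oxygen are silylated, so the acyl group can only reach the C9' oxygen.

**Step 15**
Reactants: 25 the fully silylated ester of step 14
Product: 26 [(1S,2R,3R)-7-hydroxy-1-(4-hydroxy-3-methoxyphenyl)-3-(hydroxymethyl)-6-methoxy-1,2,3,4-tetrahydronaphthalen-2-yl]methyl (E)-3-(4-hydroxyphenyl)acrylate
Conditions: TBAF (6 eq), AcOH (6 eq), THF, 0 °C → rt
Reagents that add atoms: none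
Why: Fluoride-mediated desilylation should cleave the three aryl silyl ethers and the primary TBDPS ether in one operation; the acetic acid buffer keeps phenoxide and alkoxide concentrations low so that the cinnamate ester neither migrates nor cleaves.

**Compound list**

1 | 6-bromovanillin | O=Cc1cc(OC)c(O)cc1Br | starting material
2 | 2-bromo-5-methoxy-4-(triisopropylsilyloxy)benzaldehyde | O=Cc1cc(OC)c(O[Si](C(C)C)(C(C)C)C(C)C)cc1Br | intermediate
3 | [2-bromo-5-methoxy-4-(triisopropylsilyloxy)phenyl]methanol | OCc1cc(OC)c(O[Si](C(C)C)(C(C)C)C(C)C)cc1Br | intermediate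
4 | 2-bromo-5-methoxy-4-(triisopropylsilyloxy)benzyl bromide | BrCc1cc(OC)c(O[Si](C(C)C)(C(C)C)C(C)C)cc1Br | intermediate
5 | (R)-4-benzyloxazolidin-2-one | O=C1N[C@H](Cc2ccccc2)CO1 | starting material
6 | pent-4-enoyl chloride | C=CCCC(=O)Cl | starting material
7 | (R)-4-benzyl-3-(pent-4-enoyl)oxazolidin-2-one | C=CCCC(=O)N1[C@H](Cc2ccccc2)COC1=O | intermediate
8 | sodium Z-enolate of 7 | C=CC/C=C(\[O-])N1[C@H](Cc2ccccc2)COC1=O.[Na+] | intermediate
9 | (R)-4-benzyl-3-{(S)-2-[2-bromo-5-methoxy-4-(triisopropylsilyloxy)benzyl]pent-4-enoyl}oxazolidin-2-one | C=CC[C@@H](Cc1cc(OC)c(O[Si](C(C)C)(C(C)C)C(C)C)cc1Br)C(=O)N1[C@H](Cc2ccccc2)COC1=O | intermediate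
10 | (S)-2-[2-bromo-5-methoxy-4-(triisopropylsilyloxy)benzyl]pent-4-en-1-ol | C=CC[C@@H](Cc1cc(OC)c(O[Si](C(C)C)(C(C)C)C(C)C)cc1Br)CO | intermediate
11 | TBDPS ether of 10 (S) | C=CC[C@@H](Cc1cc(OC)c(O[Si](C(C)C)(C(C)C)C(C)C)cc1Br)CO[Si](c1ccccc1)(c1ccccc1)C(C)(C)C | intermediate
12 | vanillin | O=Cc1ccc(O)c(OC)c1 | starting material
13 | 3-methoxy-4-(triisopropylsilyloxy)benzaldehyde | O=Cc1ccc(O[Si](C(C)C)(C(C)C)C(C)C)c(OC)c1 | intermediate
14 | aryllithium from 11 | C=CC[C@@H](Cc1cc(OC)c(O[Si](C(C)C)(C(C)C)C(C)C)cc1[Li])CO[Si](c1ccccc1)(c1ccccc1)C(C)(C)C | intermediate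
15 | diarylmethanol with pent-4-enyl side chain (S at the chain centre, both carbinol epimers) | C=CC[C@@H](Cc1cc(OC)c(O[Si](C(C)C)(C(C)C)C(C)C)cc1C(O)c1ccc(O[Si](C(C)C)(C(C)C)C(C)C)c(OC)c1)CO[Si](c1ccccc1)(c1ccccc1)C(C)(C)C | intermediate
16 | vicinal diol from dihydroxylation of the alkene of 15 | OCC(O)C[C@@H](Cc1cc(OC)c(O[Si](C(C)C)(C(C)C)C(C)C)cc1C(O)c1ccc(O[Si](C(C)C)(C(C)C)C(C)C)c(OC)c1)CO[Si](c1ccccc1)(c1ccccc1)C(C)(C)C | intermediate
17 | (R)-3-(tert-butyldiphenylsilyloxymethyl)-4-aryl-butanal carrying the diarylmethanol (name as in step 10) | O=CC[C@@H](Cc1cc(OC)c(O[Si](C(C)C)(C(C)C)C(C)C)cc1C(O)c1ccc(O[Si](C(C)C)(C(C)C)C(C)C)c(OC)c1)CO[Si](c1ccccc1)(c1ccccc1)C(C)(C)C | intermediate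
18 | E-pyrrolidine enamine of 17 with C1 as diarylmethyl cation, trifluoroacetate salt | COc1cc([CH+]c2cc(O[Si](C(C)C)(C(C)C)C(C)C)c(OC)cc2C[C@@H](CO[Si](c2ccccc2)(c2ccccc2)C(C)(C)C)/C=C/N2CCCC2)ccc1O[Si](C(C)C)(C(C)C)C(C)C.[O-]C(=O)C(F)(F)F | intermediate
19 | (1S,2R,3R)-tetralin-2-carbaldehyde (name as in step 11) | COc1cc([C@H]2c3cc(O[Si](C(C)C)(C(C)C)C(C)C)c(OC)cc3C[C@@H](CO[Si](c3ccccc3)(c3ccccc3)C(C)(C)C)[C@@H]2C=O)ccc1O[Si](C(C)C)(C(C)C)C(C)C | intermediate
20 | (1S,2R,3R)-tetralin-2-ylmethanol (name as in step 12) | COc1cc([C@H]2c3cc(O[Si](C(C)C)(C(C)C)C(C)C)c(OC)cc3C[C@@H](CO[Si](c3ccccc3)(c3ccccc3)C(C)(C)C)[C@@H]2CO)ccc1O[Si](C(C)C)(C(C)C)C(C)C | intermediate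
21 | (E)-p-coumaric acid | OC(=O)/C=C/c1ccc(O)cc1 | starting material
22 | tert-butyldimethylsilyl (E)-3-[4-(tert-butyldimethylsilyloxy)phenyl]acrylate | CC(C)(C)[Si](C)(C)OC(=O)/C=C/c1ccc(O[Si](C)(C)C(C)(C)C)cc1 | intermediate
23 | (E)-3-[4-(tert-butyldimethylsilyloxy)phenyl]acrylic acid | OC(=O)/C=C/c1ccc(O[Si](C)(C)C(C)(C)C)cc1 | intermediate
24 | O-acylisourea from 23 and DCC | O=C(/C=C/c1ccc(O[Si](C)(C)C(C)(C)C)cc1)OC(=NC1CCCCC1)NC1CCCCC1 | intermediate
25 | fully silylated coumarate ester (name as in step 14) | COc1cc([C@H]2c3cc(O[Si](C(C)C)(C(C)C)C(C)C)c(OC)cc3C[C@@H](CO[Si](c3ccccc3)(c3ccccc3)C(C)(C)C)[C@@H]2COC(=O)/C=C/c2ccc(O[Si](C)(C)C(C)(C)C)cc2)ccc1O[Si](C(C)C)(C(C)C)C(C)C | intermediate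
26 | CNP0403384.1, (1S,2R,3R) all-trans aryltetralin 9'-O-(E)-p-coumarate | COc1cc([C@H]2c3cc(O)c(OC)cc3C[C@@H](CO)[C@@H]2COC(=O)/C=C/c2ccc(O)cc2)ccc1O | target

**Totals**

Total step count: 15. Longest linear sequence: 12 steps (1, 2, 3, 5, 6, 7, 9, 10, 11, 12, 14, 15).

**Steps most likely to fail**

Step 11. The diarylmethyl cation may be consumed by intermolecular Friedel–Crafts alkylation of the electron-rich rings before the enamine closes, or the closure may show poor facial selectivity at C1. The fallback avoids the cation and sets C1 by hydrogenation. It sets out from 15: oxidation with MnO2 in CH2Cl2 should give the diaryl ketone F1. Lemieux–Johnson cleavage of its alkene gives the keto aldehyde F2. Intramolecular aldol condensation (dibenzylammonium trifluoroacetate, toluene, 60 °C) closes the same C1–C2 bond as a C1=C2 double bond in the dihydronaphthalene enal F3. Hydrogenation over Pd/C in EtOAc should add hydrogen to the face opposite the C3 substituent and give the all-cis aldehyde F4. Epimerization of C2 with DBU in CH2Cl2 to the all-equatorial isomer returns to the route at 19.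

Step 15. Under the basic fluoride conditions the coumaroyl group may migrate from the C9' oxygen to the freshly liberated C9 oxygen, or the ester may be cleaved by phenoxide. The fallback keeps the ester away from basic fluoride. It sets out from 20: the two aryl silyl ethers are removed selectively (TBAF, 2.2 eq, THF, −20 °C) to give the C9-silylated triol F5. A Mitsunobu esterification (PPh3, DIAD, THF, 0 °C) with unprotected p-coumaric acid 21 then engages only the primary alcohol, since the carboxylic acid is the only pronucleophile acidic enough, and gives the mono-silylated ester F6. The remaining TBDPS ether is removed with HF·pyridine in THF/pyridine, an acidic medium in which no alkoxide forms, and the route is rejoined at 26.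

Step 10. The electron-rich diarylmethanol may be over-oxidized to the benzophenone, or material may be lost by oxidative attack on the arenes, during the osmium/periodate cleavage. The fallback cleaves the alkene before the diarylmethanol exists. It sets out from 11: Lemieux–Johnson cleavage gives the bromo aldehyde F7, which is masked as the dimethyl acetal F8 (HC(OMe)3, PPTS, MeOH). Bromine–lithium exchange with t-BuLi and addition to 13 give the diarylmethanol acetal F9. Mild hydrolysis (PPTS, acetone/H2O) returns to the route at 17.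

**Further compounds**

F1 | step 11 | diaryl ketone from oxidation of 15 (S at the chain centre) | C=CC[C@@H](Cc1cc(OC)c(O[Si](C(C)C)(C(C)C)C(C)C)cc1C(=O)c1ccc(O[Si](C(C)C)(C(C)C)C(C)C)c(OC)c1)CO[Si](c1ccccc1)(c1ccccc1)C(C)(C)C
F2 | step 11 | (R)-keto aldehyde from alkene cleavage of F1 | O=CC[C@@H](Cc1cc(OC)c(O[Si](C(C)C)(C(C)C)C(C)C)cc1C(=O)c1ccc(O[Si](C(C)C)(C(C)C)C(C)C)c(OC)c1)CO[Si](c1ccccc1)(c1ccccc1)C(C)(C)C
F3 | step 11 | (R)-3-(tert-butyldiphenylsilyloxymethyl)-6-methoxy-1-[3-methoxy-4-(triisopropylsilyloxy)phenyl]-7-(triisopropylsilyloxy)-3,4-dihydronaphthalene-2-carbaldehyde | COc1cc(C2=C(C=O)[C@H](CO[Si](c3ccccc3)(c3ccccc3)C(C)(C)C)Cc3cc(OC)c(O[Si](C(C)C)(C(C)C)C(C)C)cc32)ccc1O[Si](C(C)C)(C(C)C)C(C)C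
F4 | step 11 | (1S,2S,3R) all-cis C2 epimer of 19 | COc1cc([C@H]2c3cc(O[Si](C(C)C)(C(C)C)C(C)C)c(OC)cc3C[C@@H](CO[Si](c3ccccc3)(c3ccccc3)C(C)(C)C)[C@H]2C=O)ccc1O[Si](C(C)C)(C(C)C)C(C)C
F5 | step 15 | (1S,2R,3R) triol with free phenols, free C9' hydroxyl and C9 TBDPS ether | COc1cc([C@H]2c3cc(O)c(OC)cc3C[C@@H](CO[Si](c3ccccc3)(c3ccccc3)C(C)(C)C)[C@@H]2CO)ccc1O
F6 | step 15 | C9 TBDPS ether of the target | COc1cc([C@H]2c3cc(O)c(OC)cc3C[C@@H](CO[Si](c3ccccc3)(c3ccccc3)C(C)(C)C)[C@@H]2COC(=O)/C=C/c2ccc(O)cc2)ccc1O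
F7 | step 10 | (R)-4-[2-bromo-5-methoxy-4-(triisopropylsilyloxy)phenyl]-3-(tert-butyldiphenylsilyloxymethyl)butanal | O=CC[C@@H](Cc1cc(OC)c(O[Si](C(C)C)(C(C)C)C(C)C)cc1Br)CO[Si](c1ccccc1)(c1ccccc1)C(C)(C)C
F8 | step 10 | dimethyl acetal of F7 | COC(OC)C[C@@H](Cc1cc(OC)c(O[Si](C(C)C)(C(C)C)C(C)C)cc1Br)CO[Si](c1ccccc1)(c1ccccc1)C(C)(C)C
F9 | step 10 | dimethyl acetal of 17 | COC(OC)C[C@@H](Cc1cc(OC)c(O[Si](C(C)C)(C(C)C)C(C)C)cc1C(O)c1ccc(O[Si](C(C)C)(C(C)C)C(C)C)c(OC)c1)CO[Si](c1ccccc1)(c1ccccc1)C(C)(C)C
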